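**Plan**
- Retrosynthesis: the sulfate ester and the benzyl ethers come off first. The C1–C2 bond of the tetralin is cut next, which opens the only carbocycle that has to be built. The C1–C8a aryl–carbinol bond and the C4–C3 bond of the side chain follow.
- The C1–C2 cut is possible because C1 carries a 4-hydroxy-3,5-dimethoxyphenyl ring. That ring is the aromatised form of a cyclohexadienone (p-quinone methide) whose exocyclic methide carbon is C1, and the adjacent C2 carries a CH2O arm that can be held as a formyl group, i.e. as an enamine donor.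
- Forward: the benzylic bromide of the future tetralin arene alkylates a pentenoyl imide (C4–C3). The aryl bromide is joined to O-silylsyringaldehyde by Br–Li exchange (C1–C8a). The allyl group is cut down to the aldehyde, and the tetralin ring closes by enamine 1,6-addition to the quinone methide (C1–C2).
- Stereochemistry: C3 comes from the (S)-4-benzyloxazolidinone auxiliary. C2 and C1 arise in the ring closure, relayed from C3 through a half-chair transition state and reinforced by a matched (S)-diarylprolinol catalyst.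
- Endgame: formyl reduction, phenol benzylation, sulfation of the one free alcohol, hydrogenolysis.

Key step: step 13

Remark 1: ring positions are in tetralin numbering (C1 aryl-bearing, C2 sulfated arm, C3 hydroxymethyl arm, C4 CH2, C8 the aromatic carbon next to C1).
Remark 2: the carbinol carbon of 15–18 (and C2 of diol 16) forms without control; both epimers are carried on because this carbon becomes trigonal in 19.
Remark 3: forms differing from a numbered compound only by a proton or counter-ion (enolate of 9, alkoxides, phenoxides, the sodium salt of 24 before acidification) carry no number; the target is taken as the free hydrogen sulfate, as drawn.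

**Step 1**
Reactants: 1 syringaldehyde
Product: 2 4-(benzyloxy)-3,5-dimethoxybenzaldehyde
Conditions: BnBr, K2CO3, DMF, rt
Reagents that add atoms: benzyl bromide, BrCc1ccccc1
Why: Williamson etherification of the potassium phenoxide, the only nucleophilic site, with a reactive benzylic halide.

**Step 2**
Reactants: 2 4-(benzyloxy)-3,5-dimethoxybenzaldehyde
Product: 3 4-(benzyloxy)-2-bromo-3,5-dimethoxybenzaldehyde
Conditions: NBS, DMF, rt
Reagents that add atoms: N-bromosuccinimide, O=C1CCC(=O)N1Br
Why: Electrophilic aromatic bromination in which the two open ring positions are equivalent, each ortho to one methoxy group and para to the other, while the formyl group and the first bromine should slow a second substitution.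

**Step 3**
Reactants: 3 4-(benzyloxy)-2-bromo-3,5-dimethoxybenzaldehyde
Product: 4 [4-(benzyloxy)-2-bromo-3,5-dimethoxyphenyl]methanol
Conditions: NaBH4, MeOH/THF, 0 °C
Reagents that add atoms: none
Why: Borohydride reduction of the aryl aldehyde, to which the aryl bromide and the benzyl ether are inert.

**Step 4**
Reactants: 4 [4-(benzyloxy)-2-bromo-3,5-dimethoxyphenyl]methanol
Product: 5 1-(benzyloxy)-3-bromo-4-(bromomethyl)-2,6-dimethoxybenzene
Conditions: PBr3, CH2Cl2, 0 °C
Reagents that add atoms: phosphorus tribromide, BrP(Br)Br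
Why: Conversion of the benzylic alcohol into the bromide through its phosphite ester (SN2 by bromide), short and cold enough to spare the aryl benzyl ether.

**Step 5**
Reactants: 6 pent-4-enoic acid; 7 (S)-4-benzyl-1,3-oxazolidin-2-one
Product: 9 (4S)-4-benzyl-3-(pent-4-enoyl)-1,3-oxazolidin-2-one, via pivalic mixed anhydride 8 (not isolated)
Conditions: PivCl, Et3N, THF, −20 °C; then 7, LiCl, −20 °C → rt
Reagents that add atoms: none
Why: N-acylation of the oxazolidinone by a mixed anhydride, which is attacked at its less hindered pentenoyl carbonyl and leaves the auxiliary stereocentre untouched.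

**Step 6**
Reactants: 9 (4S)-4-benzyl-3-(pent-4-enoyl)-1,3-oxazolidin-2-one; 5 1-(benzyloxy)-3-bromo-4-(bromomethyl)-2,6-dimethoxybenzene
Product: 10 (4S)-4-benzyl-3-[(2R)-2-{[4-(benzyloxy)-2-bromo-3,5-dimethoxyphenyl]methyl}pent-4-enoyl]-1,3-oxazolidin-2-one
Conditions: NaHMDS, THF, −78 °C; then 5, −78 → −40 °C
Reagents that add atoms: none
Why: Evans asymmetric alkylation, in which the chelated (Z)-sodium enolate is attacked by the benzylic bromide on the face opposite the benzyl group of the auxiliary, setting the (R) centre that becomes C3.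

**Step 7**
Reactants: 10 the alkylated imide
Product: 11 (2R)-2-{[4-(benzyloxy)-2-bromo-3,5-dimethoxyphenyl]methyl}pent-4-en-1-ol
Conditions: LiBH4, MeOH (1.1 equiv), THF, 0 °C
Reagents that add atoms: none
Why: Reductive cleavage of the exocyclic imide carbonyl with lithium borohydride, which releases the auxiliary without enolisation, so the new stereocentre is kept and the aryl bromide is untouched.

**Step 8**
Reactants: 11 the (2R)-pentenol
Product: 12 2-(benzyloxy)-5-[(2R)-2-[(benzyloxy)methyl]pent-4-en-1-yl]-4-bromo-1,3-dimethoxybenzene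
Conditions: NaH, BnBr, Bu4NI (cat.), THF/DMF, 0 °C → rt
Reagents that add atoms: benzyl bromide, BrCc1ccccc1
Why: Williamson benzylation of the primary alkoxide, which marks the future C3 arm as distinct from the C2 arm for the rest of the route.

**Step 9**
Reactants: 1 syringaldehyde
Product: 13 4-[(tert-butyldimethylsilyl)oxy]-3,5-dimethoxybenzaldehyde
Conditions: TBSCl, imidazole, DMF, rt
Reagents that add atoms: tert-butyldimethylsilyl chloride, CC(C)(C)[Si](C)(C)Cl
Why: Silylation of the phenol, which masks the acidic OH for the organolithium step and can later be removed without touching the benzyl ethers.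

**Step 10**
Reactants: 12 the aryl bromide; 13 4-[(tert-butyldimethylsilyl)oxy]-3,5-dimethoxybenzaldehyde
Product: 15 {3-(benzyloxy)-6-[(2R)-2-[(benzyloxy)methyl]pent-4-en-1-yl]-2,4-dimethoxyphenyl}{4-[(tert-butyldimethylsilyl)oxy]-3,5-dimethoxyphenyl}methanol (both carbinol epimers), via aryllithium 14 (not isolated)
Conditions: n-BuLi, THF, −78 °C; then 13, −78 → −40 °C; aq. NH4Cl
Reagents that add atoms: none
Why: Bromine–lithium exchange, faster at −78 °C than any deprotonation or ether rearrangement, followed by 1,2-addition of the aryllithium to a non-enolisable aldehyde; the carbinol centre needs no control.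

**Step 11**
Reactants: 15 the diarylmethanol
Product: 17 (3S)-3-[(benzyloxy)methyl]-4-{4-(benzyloxy)-2-[{4-[(tert-butyldimethylsilyl)oxy]-3,5-dimethoxyphenyl}(hydroxy)methyl]-3,5-dimethoxyphenyl}butanal, via vicinal diol 16 (not isolated)
Conditions: OsO4 (2 mol %), NaIO4, 2,6-lutidine, dioxane/H2O, rt
Reagents that add atoms: osmium tetroxide, O=[Os](=O)(=O)=O; sodium periodate, [Na+].[O-]I(=O)(=O)=O
Why: Lemieux–Johnson cleavage (catalytic dihydroxylation of the only alkene, then periodate cleavage of the diol) under lutidine buffering, which should spare the acid-sensitive carbinol and the fully etherified arenes; the stereocentre is β to the new aldehyde and cannot epimerise.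

**Step 12**
Reactants: 17 the silyl-protected aldehyde
Product: 18 (3S)-3-[(benzyloxy)methyl]-4-{4-(benzyloxy)-2-[hydroxy(4-hydroxy-3,5-dimethoxyphenyl)methyl]-3,5-dimethoxyphenyl}butanal
Conditions: TBAF, AcOH, THF, 0 °C; pH 7 work-up, used without chromatography
Reagents that add atoms: none
Why: Fluoride cleavage of the aryl silyl ether, fast because a phenoxide leaves, with acetic acid buffering to keep the enolisable aldehyde from aldol reactions.

**Step 13**
Reactants: 18 the p-hydroxybenzhydrol aldehyde
Product: 20 (1R,2S,3S)-7-(benzyloxy)-3-[(benzyloxy)methyl]-1-(4-hydroxy-3,5-dimethoxyphenyl)-6,8-dimethoxy-1,2,3,4-tetrahydronaphthalene-2-carbaldehyde, via p-quinone methide 19 (not isolated)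
Conditions: (S)-α,α-diphenylprolinol trimethylsilyl ether (20 mol %), 4-O2NC6H4CO2H (20 mol %), CH2Cl2, 0 °C → rt
Reagents that add atoms: none
Why: The acid assists loss of water from the benzhydrol (its cation is stabilised by the para hydroxyl of one ring and the ortho and para methoxy groups of the other) to give quinone methide 19, while the amine converts the aldehyde into its (E)-enamine; the enamine α-carbon (C2) then attacks the methide carbon (C1) in a 1,6-conjugate addition that restores the phenol, and iminium hydrolysis frees the catalyst and the C2 formyl group. The closest known reaction type is the diarylprolinol silyl ether catalysed α-alkylation of aldehydes with p-quinone methides, including closures of ortho-tethered quinone methides, together with the aminocatalytic SN1-type alkylation of aldehydes by benzhydrols. The single ring formed, the tetralin carbocycle, closes by a 6-(enolexo)-exo-trig attack that makes the C1–C2 bond. C2 is controlled by the enamine face: the (S)-catalyst shields the face that would put the formyl group cis to the C3 arm, the same face disfavoured by a half-chair with the C3 benzyloxymethyl group equatorial (matched pair), and because C2 stays enolisable it can settle into the trans arrangement. C1 is controlled by the orientation of the planar methide in that half-chair, the dienone ring taking the pseudo-equatorial site so that it ends trans to the C2 formyl group and cis to the C3 arm. The step needs one diastereomer of four, (1R,2S,3S), which the fixed (S) centre of the tether, the matched catalyst and thermodynamic correction at C2 should secure, C1 being the only centre left to kinetic control alone.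

**Step 14**
Reactants: 20 the tetralin aldehyde
Product: 21 [(1R,2S,3S)-7-(benzyloxy)-3-[(benzyloxy)methyl]-1-(4-hydroxy-3,5-dimethoxyphenyl)-6,8-dimethoxy-1,2,3,4-tetrahydronaphthalen-2-yl]methanol
Conditions: NaBH4, MeOH/THF, 0 °C
Reagents that add atoms: none
Why: Borohydride reduction of the aldehyde to the C2 hydroxymethyl arm, which also removes the only epimerisable centre from further risk.

**Step 15**
Reactants: 21 the phenol alcohol
Product: 22 [(1R,2S,3S)-7-(benzyloxy)-1-[4-(benzyloxy)-3,5-dimethoxyphenyl]-3-[(benzyloxy)methyl]-6,8-dimethoxy-1,2,3,4-tetrahydronaphthalen-2-yl]methanol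
Conditions: BnBr, K2CO3, DMF, rt → 40 °C
Reagents that add atoms: benzyl bromide, BrCc1ccccc1
Why: Chemoselective Williamson benzylation, since carbonate deprotonates the phenol but not the primary alcohol.

**Step 16**
Reactants: 22 the tribenzyl alcohol
Product: 23 sodium [(1R,2S,3S)-7-(benzyloxy)-1-[4-(benzyloxy)-3,5-dimethoxyphenyl]-3-[(benzyloxy)methyl]-6,8-dimethoxy-1,2,3,4-tetrahydronaphthalen-2-yl]methyl sulfate
Conditions: SO3·pyridine, pyridine, rt → 40 °C; then aq. NaHCO3
Reagents that add atoms: sulfur trioxide–pyridine complex, O=S(=O)([O-])[n+]1ccccc1; sodium hydrogencarbonate, [Na+].OC(=O)[O-]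
Why: O-sulfation of the only free hydroxyl group with the sulfur trioxide–amine complex, the half-ester being isolated as its sodium salt so that no pyridine is carried into the hydrogenolysis.

**Step 17**
Reactants: 23 the sodium sulfate
Product: 24 [(1R,2S,3S)-7-hydroxy-1-(4-hydroxy-3,5-dimethoxyphenyl)-3-(hydroxymethyl)-6,8-dimethoxy-1,2,3,4-tetrahydronaphthalen-2-yl]methyl hydrogen sulfate
Conditions: H2 (1 atm), 10% Pd/C, MeOH/H2O, rt; then 1 M HCl (1.0 equiv), 0 °C, C18 desalting
Reagents that add atoms: none
Why: Catalytic hydrogenolysis of the two aryl benzyl ethers and the alkyl benzyl ether under neutral conditions, to which sulfate ester salts and the heteroatom-free diarylmethine C1 are inert, followed by protonation of the sulfate.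

**Compound list**
1 | syringaldehyde (4-hydroxy-3,5-dimethoxybenzaldehyde) | COc1cc(C=O)cc(OC)c1O | starting material
2 | 4-(benzyloxy)-3,5-dimethoxybenzaldehyde | COc1cc(C=O)cc(OC)c1OCc1ccccc1 | intermediate
3 | 4-(benzyloxy)-2-bromo-3,5-dimethoxybenzaldehyde | COc1cc(C=O)c(Br)c(OC)c1OCc1ccccc1 | intermediate
4 | [4-(benzyloxy)-2-bromo-3,5-dimethoxyphenyl]methanol | COc1cc(CO)c(Br)c(OC)c1OCc1ccccc1 | intermediate
5 | 1-(benzyloxy)-3-bromo-4-(bromomethyl)-2,6-dimethoxybenzene | COc1cc(CBr)c(Br)c(OC)c1OCc1ccccc1 | intermediate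
6 | pent-4-enoic acid | C=CCCC(=O)O | starting material
7 | (S)-4-benzyl-1,3-oxazolidin-2-one | O=C1N[C@@H](Cc2ccccc2)CO1 | starting material
8 | pent-4-enoic pivalic anhydride (formed in the flask) | C=CCCC(=O)OC(=O)C(C)(C)C | intermediate
9 | (4S)-4-benzyl-3-(pent-4-enoyl)-1,3-oxazolidin-2-one | C=CCCC(=O)N1C(=O)OC[C@@H]1Cc1ccccc1 | intermediate
10 | (4S)-4-benzyl-3-[(2R)-2-{[4-(benzyloxy)-2-bromo-3,5-dimethoxyphenyl]methyl}pent-4-enoyl]-1,3-oxazolidin-2-one | C=CC[C@H](Cc1cc(OC)c(OCc2ccccc2)c(OC)c1Br)C(=O)N1C(=O)OC[C@@H]1Cc1ccccc1 | intermediate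
11 | (2R)-2-{[4-(benzyloxy)-2-bromo-3,5-dimethoxyphenyl]methyl}pent-4-en-1-ol | C=CC[C@H](Cc1cc(OC)c(OCc2ccccc2)c(OC)c1Br)CO | intermediate
12 | 2-(benzyloxy)-5-[(2R)-2-[(benzyloxy)methyl]pent-4-en-1-yl]-4-bromo-1,3-dimethoxybenzene | C=CC[C@H](Cc1cc(OC)c(OCc2ccccc2)c(OC)c1Br)COCc1ccccc1 | intermediate
13 | 4-[(tert-butyldimethylsilyl)oxy]-3,5-dimethoxybenzaldehyde | COc1cc(C=O)cc(OC)c1O[Si](C)(C)C(C)(C)C | intermediate
14 | {3-(benzyloxy)-6-[(2R)-2-[(benzyloxy)methyl]pent-4-en-1-yl]-2,4-dimethoxyphenyl}lithium (formed in the flask) | C=CC[C@H](Cc1cc(OC)c(OCc2ccccc2)c(OC)c1[Li])COCc1ccccc1 | intermediate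
15 | {3-(benzyloxy)-6-[(2R)-2-[(benzyloxy)methyl]pent-4-en-1-yl]-2,4-dimethoxyphenyl}{4-[(tert-butyldimethylsilyl)oxy]-3,5-dimethoxyphenyl}methanol, both carbinol epimers | C=CC[C@H](Cc1cc(OC)c(OCc2ccccc2)c(OC)c1C(O)c1cc(OC)c(O[Si](C)(C)C(C)(C)C)c(OC)c1)COCc1ccccc1 | intermediate
16 | (4S)-4-[(benzyloxy)methyl]-5-{4-(benzyloxy)-2-[{4-[(tert-butyldimethylsilyl)oxy]-3,5-dimethoxyphenyl}(hydroxy)methyl]-3,5-dimethoxyphenyl}pentane-1,2-diol, epimers at C2 and at the carbinol (formed in the flask) | OCC(O)C[C@H](Cc1cc(OC)c(OCc2ccccc2)c(OC)c1C(O)c1cc(OC)c(O[Si](C)(C)C(C)(C)C)c(OC)c1)COCc1ccccc1 | intermediate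
17 | (3S)-3-[(benzyloxy)methyl]-4-{4-(benzyloxy)-2-[{4-[(tert-butyldimethylsilyl)oxy]-3,5-dimethoxyphenyl}(hydroxy)methyl]-3,5-dimethoxyphenyl}butanal, both carbinol epimers | O=CC[C@H](Cc1cc(OC)c(OCc2ccccc2)c(OC)c1C(O)c1cc(OC)c(O[Si](C)(C)C(C)(C)C)c(OC)c1)COCc1ccccc1 | intermediate
18 | (3S)-3-[(benzyloxy)methyl]-4-{4-(benzyloxy)-2-[hydroxy(4-hydroxy-3,5-dimethoxyphenyl)methyl]-3,5-dimethoxyphenyl}butanal, both carbinol epimers | O=CC[C@H](Cc1cc(OC)c(OCc2ccccc2)c(OC)c1C(O)c1cc(OC)c(O)c(OC)c1)COCc1ccccc1 | intermediate
19 | (3S)-3-[(benzyloxy)methyl]-4-{4-(benzyloxy)-2-[(3,5-dimethoxy-4-oxocyclohexa-2,5-dien-1-ylidene)methyl]-3,5-dimethoxyphenyl}butanal (p-quinone methide, formed in the flask) | COC1=CC(=Cc2c(OC)c(OCc3ccccc3)c(OC)cc2C[C@H](COCc2ccccc2)CC=O)C=C(OC)C1=O | intermediate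
20 | (1R,2S,3S)-7-(benzyloxy)-3-[(benzyloxy)methyl]-1-(4-hydroxy-3,5-dimethoxyphenyl)-6,8-dimethoxy-1,2,3,4-tetrahydronaphthalene-2-carbaldehyde | COc1cc([C@@H]2c3c(cc(OC)c(OCc4ccccc4)c3OC)C[C@H](COCc3ccccc3)[C@H]2C=O)cc(OC)c1O | intermediate
21 | [(1R,2S,3S)-7-(benzyloxy)-3-[(benzyloxy)methyl]-1-(4-hydroxy-3,5-dimethoxyphenyl)-6,8-dimethoxy-1,2,3,4-tetrahydronaphthalen-2-yl]methanol | COc1cc([C@@H]2c3c(cc(OC)c(OCc4ccccc4)c3OC)C[C@H](COCc3ccccc3)[C@H]2CO)cc(OC)c1O | intermediate
22 | [(1R,2S,3S)-7-(benzyloxy)-1-[4-(benzyloxy)-3,5-dimethoxyphenyl]-3-[(benzyloxy)methyl]-6,8-dimethoxy-1,2,3,4-tetrahydronaphthalen-2-yl]methanol | COc1cc([C@@H]2c3c(cc(OC)c(OCc4ccccc4)c3OC)C[C@H](COCc3ccccc3)[C@H]2CO)cc(OC)c1OCc1ccccc1 | intermediate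
23 | sodium [(1R,2S,3S)-7-(benzyloxy)-1-[4-(benzyloxy)-3,5-dimethoxyphenyl]-3-[(benzyloxy)methyl]-6,8-dimethoxy-1,2,3,4-tetrahydronaphthalen-2-yl]methyl sulfate | COc1cc([C@@H]2c3c(cc(OC)c(OCc4ccccc4)c3OC)C[C@H](COCc3ccccc3)[C@H]2COS(=O)(=O)[O-])cc(OC)c1OCc1ccccc1.[Na+] | intermediate
24 | [(1R,2S,3S)-7-hydroxy-1-(4-hydroxy-3,5-dimethoxyphenyl)-3-(hydroxymethyl)-6,8-dimethoxy-1,2,3,4-tetrahydronaphthalen-2-yl]methyl hydrogen sulfate (CNP0111670.1) | COc1cc([C@@H]2c3c(cc(OC)c(O)c3OC)C[C@H](CO)[C@H]2COS(=O)(=O)O)cc(OC)c1O | target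

**Step count**
Total: 17 steps. Longest linear sequence: 15 steps (1–4, 6–8, 10–17, from syringaldehyde).

**Steps most likely to fail**

1. Step 13: loss of facial control at the methide carbon. The methoxy group peri to C1 may push the dienone ring into the pseudoaxial site of the closing half-chair and so lead to 1,2-cis material, and closure through the free enol without the catalyst may erode selectivity further. The fallback sets out from 17 and returns at 20, and takes the amine out of the bond-forming event. Compound 17 would be silylated twice with TBSOTf/Et3N (CH2Cl2, 0 °C) to the tert-butyldimethylsilyl enol ether with silylated carbinol oxygen F1. Ionisation of F1 with catalytic TMSOTf at −78 °C should close the ring by a Mukaiyama-type SN1 alkylation of the enol silane by the diarylmethyl cation, a low-temperature closure steered by the C3 centre alone, giving the O-silyl tetralin aldehyde F2. DBU would correct C2 if needed, and TBAF/AcOH would then give 20.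

2. Step 12: premature ionisation of the unprotected p-hydroxybenzhydrol during desilylation and work-up, followed by oligomerisation of the quinone methide or unselective closure, besides fluoride-induced aldol reactions of the aldehyde. The fallback sets out from 17 and returns at 19, so the free phenol is never isolated. Compound 17 would be acetylated (Ac2O, pyridine, DMAP) to the benzhydryl acetate F3. Fluoride (CsF or TBAF) would then be added to F3 in the presence of the aminocatalyst, so that desilylation is followed at once by 1,6-elimination of acetate. This should give 19 in the flask, which closes to 20 as in step 13.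

3. Step 10: slow addition of the di-ortho-substituted aryllithium to the electron-rich aldehyde, so that protonation to the debrominated arene and attack at the aryl silyl ether take over. The fallback sets out from 12 and returns at 15, and reverses the polarity of the union. Aryllithium 14 would be trapped with DMF, a small electrophile, to give the hindered benzaldehyde F4. Commercial 4-bromo-2,6-dimethoxyphenol would be silylated (TBSCl, imidazole) to the aryl bromide F5 and converted with magnesium in THF into the unhindered arylmagnesium bromide F6. Addition of F6 to F4 should give 15.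

**Further compounds**
F1 | step 13 | tert-butyldimethylsilyl enol ether of 17 with the carbinol oxygen also silylated, (3S), E/Z and carbinol epimers | CC(C)(C)[Si](C)(C)OC=C[C@H](Cc1cc(OC)c(OCc2ccccc2)c(OC)c1C(O[Si](C)(C)C(C)(C)C)c1cc(OC)c(O[Si](C)(C)C(C)(C)C)c(OC)c1)COCc1ccccc1
F2 | step 13 | (1R,2S,3S)-7-(benzyloxy)-3-[(benzyloxy)methyl]-1-{4-[(tert-butyldimethylsilyl)oxy]-3,5-dimethoxyphenyl}-6,8-dimethoxy-1,2,3,4-tetrahydronaphthalene-2-carbaldehyde | COc1cc([C@@H]2c3c(cc(OC)c(OCc4ccccc4)c3OC)C[C@H](COCc3ccccc3)[C@H]2C=O)cc(OC)c1O[Si](C)(C)C(C)(C)C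
F3 | step 12 | {3-(benzyloxy)-6-[(2S)-2-[(benzyloxy)methyl]-4-oxobutyl]-2,4-dimethoxyphenyl}{4-[(tert-butyldimethylsilyl)oxy]-3,5-dimethoxyphenyl}methyl acetate, both epimers at the acetoxy carbon | O=CC[C@H](Cc1cc(OC)c(OCc2ccccc2)c(OC)c1C(OC(C)=O)c1cc(OC)c(O[Si](C)(C)C(C)(C)C)c(OC)c1)COCc1ccccc1
F4 | step 10 | 3-(benzyloxy)-6-[(2R)-2-[(benzyloxy)methyl]pent-4-en-1-yl]-2,4-dimethoxybenzaldehyde | C=CC[C@H](Cc1cc(OC)c(OCc2ccccc2)c(OC)c1C=O)COCc1ccccc1
F5 | step 10 | (4-bromo-2,6-dimethoxyphenoxy)(tert-butyl)dimethylsilane | COc1cc(Br)cc(OC)c1O[Si](C)(C)C(C)(C)C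
F6 | step 10 | {4-[(tert-butyldimethylsilyl)oxy]-3,5-dimethoxyphenyl}magnesium bromide | COc1cc([Mg]Br)cc(OC)c1O[Si](C)(C)C(C)(C)C
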